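**Plan**

- Numbering: C7 and C7' are the two ArCH–O carbons, C8 is the CH bridgehead, C8' the C(OH) bridgehead, and C9 and C9' the OCH2 carbons. Ring A = C7–O–C9'–C8'–C8, ring B = C7'–O–C9–C8–C8'.
- Cuts, in retrosynthetic order: first the C7–H and C7'–H bonds and the two aryl–C bonds, back to a cis-fused bislactone with C7 and C7' as carbonyl carbons. Then the acyl C7'–O bond of ring B and the C8–C9 bond, back to a ring A lactone carrying OH and CO2Me on C8'. Last, the C7–O and O–C9' bonds of ring A.
- Enabling feature: in the ring A lactone the quaternary C8' is flanked by two CH2 groups, C8 and C9', which differ only through the ring oxygen between C9' and C7. With this oxygen removed, C7, C8, C8' and C9' form a mirror-symmetric 3,3-disubstituted cyclobutanone, so one enantioselective oxygen insertion gives ring A and the tertiary carbinol centre at once.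
- Forward order: cyclobutanone, ring A by ring expansion, C9 onto C8 and ring B by translactonisation, both aryl groups by aryllithium addition, both benzylic C–H bonds by silane reduction, phenols freed last.
- Stereochemistry: C8' (S) comes from the chiral phosphoric acid. C8 (R in the target) comes from attack anti to the C8' alkoxide, secured because only the cis isomer can close ring B. C7 (R) and C7' (S) come from hydride delivery to the convex face, which places both aryl groups endo, as the target requires (H7, H8, H7' and the C8' OH all on one face).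

Key step: step 5

Assumption: the sense of induction of the phosphoric acid on the cyclobutanone of the key step cannot be predicted with confidence, so the enantiomer of the acid that favours the (S)-lactone is the one to be used.

**Step 1**
Reactants: 1 3-oxocyclobutane-1-carboxylic acid
Product: 2 methyl 3,3-dimethoxycyclobutane-1-carboxylate
Conditions: HC(OMe)3 (3 equiv), TsOH·H2O (5 mol%), MeOH, reflux
Reagents that add atoms: methanol, CO; trimethyl orthoformate, COC(OC)OC
Why: Fischer esterification and dimethyl ketal formation run together under acid catalysis because the orthoformate consumes the water of both equilibria, and the strained ketone ketalises readily since the change to sp3 relieves angle strain.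

**Step 2**
Reactants: 2 methyl 3,3-dimethoxycyclobutane-1-carboxylate
Product: 3 methyl 1-hydroxy-3,3-dimethoxycyclobutane-1-carboxylate
Conditions: LiN(iPr)2 (1.15 equiv), THF, −78 °C; 2-(phenylsulfonyl)-3-phenyloxaziridine (1.3 equiv), −78 °C; AcOH
Reagents that add atoms: 2-(phenylsulfonyl)-3-phenyloxaziridine, O=S(=O)(c1ccccc1)N1OC1c1ccccc1
Why: Davis oxidation of a lithium ester enolate, whose carbon attacks the electrophilic oxaziridine oxygen, on a substrate that has no β-leaving group and a base-stable ketal, and without a stereochemical issue because the product keeps its mirror plane.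

**Step 3**
Reactants: 3 methyl 1-hydroxy-3,3-dimethoxycyclobutane-1-carboxylate; 4 benzyl bromide
Product: 5 methyl 1-(benzyloxy)-3,3-dimethoxycyclobutane-1-carboxylate
Conditions: NaH (1.3 equiv), BnBr (1.3 equiv), DMF, 0 °C → rt
Reagents that add atoms: benzyl bromide 4, BrCc1ccccc1
Why: Williamson ether synthesis on the sodium alkoxide of a tertiary α-hydroxy ester with a reactive benzylic halide in a dipolar aprotic solvent that makes up for the hindrance, while the ester has no α-hydrogen left and the ketal is inert to base.

**Step 4**
Reactants: 5 methyl 1-(benzyloxy)-3,3-dimethoxycyclobutane-1-carboxylate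
Product: 6 methyl 1-(benzyloxy)-3-oxocyclobutane-1-carboxylate (achiral, mirror plane through C1 and C3)
Conditions: 1 M aq. HCl, acetone, rt
Reagents that add atoms: water, O
Why: Acid-catalysed ketal hydrolysis, driven by excess water, in which the methyl ester and the benzyl ether survive dilute acid at room temperature and loss of benzyl alcohol is not expected because it would have to give a cyclobutenone.

**Step 5**
Reactants: 6 methyl 1-(benzyloxy)-3-oxocyclobutane-1-carboxylate
Product: 8 methyl (S)-3-(benzyloxy)-5-oxotetrahydrofuran-3-carboxylate, via Criegee perhydrate 7 (not isolated)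
Conditions: 3,3'-di(pyren-1-yl)-5,5',6,6',7,7',8,8'-octahydro-1,1'-binaphthalene-2,2'-diyl hydrogen phosphate (10 mol%, using the enantiomer that gives (S)-8), 30% aq. H2O2 (1.5 equiv), CHCl3, −40 °C
Reagents that add atoms: hydrogen peroxide, OO
Why: Hydrogen peroxide, activated by hydrogen bonding to the phosphoric acid, adds to the strain-activated ketone to give the Criegee perhydrate 7, and the acid, bridging the carbinol OH and the distal peroxide oxygen, triggers the 1,2-shift of the CH2 group that lies antiperiplanar to the O–O bond while water departs. The closest known reaction type is the chiral Brønsted acid catalysed asymmetric Baeyer–Villiger oxidation of prochiral 3-substituted cyclobutanones with aqueous H2O2 to β-substituted γ-butyrolactones, applied here to a 3,3-disubstituted member of the class. Ring A is not closed end to end but arises by ring expansion of the four-membered carbocycle to the five-membered lactone: the C7–C9' bond is exchanged for C7–O and O–C9', the migrating CH2 becoming C9' and the remaining one C8. No bond to C8' is made or broken, so this carbon becomes stereogenic only because its two CH2 neighbours are made different, and its (S) configuration is fixed by the catalyst pocket, which decides which enantiotopic C–C bond can align with the O–O bond. The step needs enantiotopic group selectivity and chemoselectivity: the puckered ring presents a flat, π-stacking benzyloxy group and a hydrogen-bond-accepting ester of different shape on C8', which should orient the perhydrate in the pocket, while ring strain lets the ketone react at −40 °C under conditions that leave ester and benzyl ether alone and suppress the uncatalysed background. Residual minor enantiomer should be removable by recrystallisation at the stage of the bislactone made in step 7.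

**Step 6**
Reactants: 8 methyl (S)-3-(benzyloxy)-5-oxotetrahydrofuran-3-carboxylate
Product: 9 methyl (S)-3-hydroxy-5-oxotetrahydrofuran-3-carboxylate
Conditions: H2 (1 atm), 10% Pd/C, EtOAc, rt; filtration, evaporation
Reagents that add atoms: none
Why: Catalytic hydrogenolysis of a benzyl ether under neutral conditions, which cleaves only the O–CH2Ph bond, so that lactone, ester and the configuration at C8' stay untouched and the free hydroxyl needed for the dianion chemistry is released.

**Step 7**
Reactants: 9 methyl (S)-3-hydroxy-5-oxotetrahydrofuran-3-carboxylate; 10 formaldehyde (monomer in THF, from cracking of commercial paraformaldehyde)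
Product: 12 (3aS,6aS)-3a-hydroxytetrahydro-1H,3H-furo[3,4-c]furan-1,4-dione (cis-fused bislactone; C7 and C7' are the carbonyl carbons), via hydroxymethyl lactone 11 (not isolated)
Conditions: LiN(iPr)2 (2.3 equiv), THF, −78 °C; CH2O (1.5 equiv), −78 → −50 °C; AcOH (2.5 equiv), non-aqueous work-up; crude: camphor-10-sulfonic acid (10 mol%), PhMe, 50 °C; recrystallisation
Reagents that add atoms: formaldehyde 10, C=O
Why: Aldol addition of a β-alkoxide lactone enolate dianion (Fráter–Seebach logic, known for β-hydroxy-γ-butyrolactones): the oxyanion on C8' cannot leave, so β-elimination is shut off, formaldehyde should approach C8 opposite to the solvated lithium alkoxide and hence cis to the ester (4S in 11), and only this isomer can close ring B by 5-exo-trig transesterification onto C7', so that the cis-fused bislactone differs in constitution from any C8 epimer and is easily separated from it.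

**Step 8**
Reactants: 13 4-bromo-2-methoxyphenol
Product: 14 (4-bromo-2-methoxyphenoxy)(tert-butyl)dimethylsilane
Conditions: t-BuMe2SiCl (1.1 equiv), imidazole (1.1 equiv), DMF, rt
Reagents that add atoms: tert-butyldimethylsilyl chloride, CC(C)(C)[Si](C)(C)Cl
Why: Silyl ether formation from a phenol with a silyl chloride and imidazole, chosen because the aryl silyl ether tolerates bromine–lithium exchange and cold BF3·OEt2 and is later removed by fluoride without acid.

**Step 9**
Reactants: 12 (3aS,6aS)-3a-hydroxytetrahydro-1H,3H-furo[3,4-c]furan-1,4-dione; 14 (4-bromo-2-methoxyphenoxy)(tert-butyl)dimethylsilane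
Product: 16 (3aS,6aS)-1,4-bis[4-(tert-butyldimethylsilyloxy)-3-methoxyphenyl]tetrahydro-1H,3H-furo[3,4-c]furan-1,3a,4-triol (bis-hemiketal; C7/C7' anomers unassigned), via aryllithium 15 (not isolated)
Conditions: 14 (3.3 equiv), n-BuLi (3.2 equiv), THF, −78 °C, 30 min; 12 in THF, −78 °C, 2 h; AcOH, −78 °C
Reagents that add atoms: aryl bromide 14 (two aryl groups), COc1cc(Br)ccc1O[Si](C)(C)C(C)(C)C
Why: Bromine–lithium exchange followed by 1,2-addition of an aryllithium to lactone carbonyl groups, the reaction type used for C-aryl glycosides and for furofuranone lactones: the first equivalent turns the C8' hydroxyl into an alkoxide that cannot be eliminated, the next two add to C7 and C7', the cyclic lithium hemiketal alkoxides persist at −78 °C so that no ketone is offered to further aryllithium, and C8 and C8' are not touched.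

**Step 10**
Reactants: 16 (3aS,6aS)-1,4-bis[4-(tert-butyldimethylsilyloxy)-3-methoxyphenyl]tetrahydro-1H,3H-furo[3,4-c]furan-1,3a,4-triol
Product: 17 (1R,3aS,4S,6aR)-1,4-bis[4-(tert-butyldimethylsilyloxy)-3-methoxyphenyl]tetrahydro-1H,3H-furo[3,4-c]furan-3a-ol (both aryl groups endo)
Conditions: Et3SiH (8 equiv), BF3·OEt2 (3 equiv), CH2Cl2, −78 → −40 °C; Et3N, then aq. NaHCO3 at −40 °C
Reagents that add atoms: none
Why: Ionic reduction of aryl hemiketals (silane with Lewis acid): BF3·OEt2 ionises each hemiketal to an aryl-stabilised oxocarbenium ion, Et3SiH delivers hydride on the convex face of the cis-fused bicycle, on the side of H8 and of the small free C8' hydroxyl, which sets C7 as R and C7' as S with both aryl groups endo, and the low temperature together with the cold basic quench keeps this kinetic product from Lewis acid epimerisation at the benzylic ethers.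

**Step 11**
Reactants: 17 (1R,3aS,4S,6aR)-1,4-bis[4-(tert-butyldimethylsilyloxy)-3-methoxyphenyl]tetrahydro-1H,3H-furo[3,4-c]furan-3a-ol
Product: 18 (1R,3aS,4S,6aR)-1,4-bis(4-hydroxy-3-methoxyphenyl)tetrahydro-1H,3H-furo[3,4-c]furan-3a-ol (target, CNP0138682.2)
Conditions: Bu4NF (2.4 equiv), AcOH (2.4 equiv), THF, 0 °C
Reagents that add atoms: none
Why: Fluoride-induced cleavage of aryl silyl ethers, buffered with acetic acid so that no long-lived phenoxide can open the benzylic ethers through a quinone methide, which leaves all four stereocentres as set.

**Compound list**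

1 | 3-oxocyclobutane-1-carboxylic acid | O=C1CC(C(=O)O)C1 | starting material
2 | methyl 3,3-dimethoxycyclobutane-1-carboxylate | COC(=O)C1CC(OC)(OC)C1 | intermediate
3 | methyl 1-hydroxy-3,3-dimethoxycyclobutane-1-carboxylate | COC(=O)C1(O)CC(OC)(OC)C1 | intermediate
4 | benzyl bromide | BrCc1ccccc1 | starting material
5 | methyl 1-(benzyloxy)-3,3-dimethoxycyclobutane-1-carboxylate | COC(=O)C1(OCc2ccccc2)CC(OC)(OC)C1 | intermediate
6 | methyl 1-(benzyloxy)-3-oxocyclobutane-1-carboxylate | COC(=O)C1(OCc2ccccc2)CC(=O)C1 | intermediate
7 | methyl 1-(benzyloxy)-3-hydroperoxy-3-hydroxycyclobutane-1-carboxylate (Criegee perhydrate, not isolated) | COC(=O)C1(OCc2ccccc2)CC(O)(OO)C1 | intermediate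
8 | methyl (S)-3-(benzyloxy)-5-oxotetrahydrofuran-3-carboxylate | O=C1C[C@@](OCc2ccccc2)(C(=O)OC)CO1 | intermediate
9 | methyl (S)-3-hydroxy-5-oxotetrahydrofuran-3-carboxylate | O=C1C[C@@](O)(C(=O)OC)CO1 | intermediate
10 | formaldehyde | C=O | starting material
11 | methyl (3S,4S)-3-hydroxy-4-(hydroxymethyl)-5-oxotetrahydrofuran-3-carboxylate (CH2OH cis to CO2Me, not isolated) | O=C1OC[C@](O)(C(=O)OC)[C@@H]1CO | intermediate
12 | (3aS,6aS)-3a-hydroxytetrahydro-1H,3H-furo[3,4-c]furan-1,4-dione | O=C1OC[C@@]2(O)[C@@H]1COC2=O | intermediate
13 | 4-bromo-2-methoxyphenol | COc1cc(Br)ccc1O | starting material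
14 | (4-bromo-2-methoxyphenoxy)(tert-butyl)dimethylsilane | COc1cc(Br)ccc1O[Si](C)(C)C(C)(C)C | intermediate
15 | [4-(tert-butyldimethylsilyloxy)-3-methoxyphenyl]lithium (not isolated) | COc1cc([Li])ccc1O[Si](C)(C)C(C)(C)C | intermediate
16 | (3aS,6aS)-1,4-bis[4-(tert-butyldimethylsilyloxy)-3-methoxyphenyl]tetrahydro-1H,3H-furo[3,4-c]furan-1,3a,4-triol | COc1cc(C2(O)OC[C@@]3(O)[C@@H]2COC3(O)c2ccc(O[Si](C)(C)C(C)(C)C)c(OC)c2)ccc1O[Si](C)(C)C(C)(C)C | intermediate
17 | (1R,3aS,4S,6aR)-1,4-bis[4-(tert-butyldimethylsilyloxy)-3-methoxyphenyl]tetrahydro-1H,3H-furo[3,4-c]furan-3a-ol | COc1cc([C@@H]2OC[C@@]3(O)[C@@H]2CO[C@H]3c2ccc(O[Si](C)(C)C(C)(C)C)c(OC)c2)ccc1O[Si](C)(C)C(C)(C)C | intermediate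
18 | (1R,3aS,4S,6aR)-1,4-bis(4-hydroxy-3-methoxyphenyl)tetrahydro-1H,3H-furo[3,4-c]furan-3a-ol | COc1cc([C@@H]2OC[C@@]3(O)[C@@H]2CO[C@H]3c2ccc(O)c(OC)c2)ccc1O | target

Total step count: 11.
Longest linear sequence: 10 steps (steps 1–7 and 9–11, from 1 to 18). Step 8 is a one-step branch.

**Steps most likely to fail**

**Step 5.** Discrimination between the two enantiotopic CH2 groups may be too weak, because the two substituents on C8' are similar in size and both sit far from the reacting carbonyl group.

Fallback (sets out from 6, comes back at 8): oxygen insertion without asymmetric catalysis, followed by resolution through covalent diastereomers.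
- Oxidation of 6 with mCPBA/NaHCO3 in CH2Cl2 should give racemic methyl 3-(benzyloxy)-5-oxotetrahydrofuran-3-carboxylate F1.
- Warming with (S)-1-phenylethylamine should open the lactone rather than the hindered ester, giving two diastereomeric hydroxy amides. From these, methyl (S)-2-(benzyloxy)-2-(hydroxymethyl)-4-oxo-4-{[(S)-1-phenylethyl]amino}butanoate F2 is separated by crystallisation or chromatography.
- TsOH·H2O in hot toluene then relactonises it to 8 and releases the amine.

**Step 7.** Three processes may erode the step: poor facial selectivity at C8 (the ester on the face to be attacked is not small), repeated hydroxymethylation, and retro-aldol loss of formaldehyde on warming.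

Fallback (sets out from 9, comes back at 12): C9 is brought in at the aldehyde oxidation level, and C8 is set by directed hydrogenation instead of by enolate attack.
- The dianion of 9 is formylated with methyl formate (Claisen condensation) to methyl (S)-3-hydroxy-4-(hydroxymethylidene)-5-oxotetrahydrofuran-3-carboxylate F3. In this compound C8 is planar and a second acylation is not possible.
- Selective O-acetylation of the acidic enol (AcCl, Et3N, CH2Cl2, −20 °C) gives methyl (S)-4-(acetoxymethylidene)-3-hydroxy-5-oxotetrahydrofuran-3-carboxylate F4.
- Hydroxyl-directed hydrogenation with [Rh(nbd)(dppb)]BF4 and H2 in CH2Cl2 delivers hydrogen to C8 from the face of the coordinating C8' hydroxyl. This gives methyl (3S,4S)-4-(acetoxymethyl)-3-hydroxy-5-oxotetrahydrofuran-3-carboxylate F5, with C9 cis to the ester.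
- Acid methanolysis (HCl in MeOH), then camphor-10-sulfonic acid in warm toluene, removes the acetate and closes ring B to 12.

**Step 9.** Three processes may compete with clean double addition: enolisation at C8 by the basic aryllithium, premature collapse of the tetrahedral adducts followed by over-addition, and retro-aldol cleavage of the C8–C8' bond.

Fallback (sets out from 12, comes back at 16): acylation of the aryllithium by open-chain Weinreb amides instead of addition to the lactones.
- MeNH(OMe)·HCl/AlMe3 in CH2Cl2 opens both lactones to (2S,3S)-2-hydroxy-2,3-bis(hydroxymethyl)-N1,N4-dimethoxy-N1,N4-dimethylbutanediamide F6.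
- Et3SiCl/imidazole caps the two primary hydroxyls to give (2S,3S)-2-hydroxy-N1,N4-dimethoxy-N1,N4-dimethyl-2,3-bis[(triethylsilyloxy)methyl]butanediamide F7.
- Aryllithium 15 (3.3 equiv, THF, −78 °C) forms chelated adducts that cannot release a ketone before the quench. This gives (2S,3S)-1,4-bis[4-(tert-butyldimethylsilyloxy)-3-methoxyphenyl]-2-hydroxy-2,3-bis[(triethylsilyloxy)methyl]butane-1,4-dione F8.
- AcOH/THF/H2O removes the two primary triethylsilyl ethers while the aryl silyl ethers stay, and the freed hydroxy ketones close to 16.

**Further compounds**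

F1 | step 5 | racemic methyl 3-(benzyloxy)-5-oxotetrahydrofuran-3-carboxylate | O=C1CC(OCc2ccccc2)(C(=O)OC)CO1
F2 | step 5 | methyl (S)-2-(benzyloxy)-2-(hydroxymethyl)-4-oxo-4-{[(S)-1-phenylethyl]amino}butanoate | C[C@H](NC(=O)C[C@@](OCc1ccccc1)(C(=O)OC)CO)c1ccccc1
F3 | step 7 | methyl (S)-3-hydroxy-4-(hydroxymethylidene)-5-oxotetrahydrofuran-3-carboxylate | O=C1OC[C@](O)(C(=O)OC)C1=CO
F4 | step 7 | methyl (S)-4-(acetoxymethylidene)-3-hydroxy-5-oxotetrahydrofuran-3-carboxylate | O=C1OC[C@](O)(C(=O)OC)C1=COC(C)=O
F5 | step 7 | methyl (3S,4S)-4-(acetoxymethyl)-3-hydroxy-5-oxotetrahydrofuran-3-carboxylate | O=C1OC[C@](O)(C(=O)OC)[C@@H]1COC(C)=O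
F6 | step 9 | (2S,3S)-2-hydroxy-2,3-bis(hydroxymethyl)-N1,N4-dimethoxy-N1,N4-dimethylbutanediamide | CON(C)C(=O)[C@@H](CO)[C@](O)(CO)C(=O)N(C)OC
F7 | step 9 | (2S,3S)-2-hydroxy-N1,N4-dimethoxy-N1,N4-dimethyl-2,3-bis[(triethylsilyloxy)methyl]butanediamide | CON(C)C(=O)[C@@H](CO[Si](CC)(CC)CC)[C@](O)(CO[Si](CC)(CC)CC)C(=O)N(C)OC
F8 | step 9 | (2S,3S)-1,4-bis[4-(tert-butyldimethylsilyloxy)-3-methoxyphenyl]-2-hydroxy-2,3-bis[(triethylsilyloxy)methyl]butane-1,4-dione | COc1cc(C(=O)[C@@H](CO[Si](CC)(CC)CC)[C@](O)(CO[Si](CC)(CC)CC)C(=O)c2ccc(O[Si](C)(C)C(C)(C)C)c(OC)c2)ccc1O[Si](C)(C)C(C)(C)C
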